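The decalin is numbered clerodane-style: ring A = C1–C5 and C10, ring B = C5–C10, C11 = benzylic CH2. The route rests on cutting the C4–C5 bond of cyclohexene ring A. An intramolecular Heck reaction exploits the quaternary C5 beside the C3=C4 alkene and the cis C5/C10 fusion. A (Z)-alkenyl iodide (C3=C4–I) tethered to C10 adds to C5 of the ring B alkene C5=C6, which closes ring A, creates C5 and places the trisubstituted alkene in one operation. The precursor is a benzoxazolylmethyl-substituted 1-methylcyclohexene. Its C8/C9 centres come from asymmetric conjugate methylation–benzylation, its C10 centre from a stereospecific Pd/formate reduction.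

Key step: step 14

Remark: Ar = 5-methoxy-2-methyl-6-(triisopropylsilyloxy)-1,3-benzoxazol-7-yl; β is the face of ring B that carries the C8 and C9 methyl groups and α the opposite face; 4-methoxybenzene-1,3-diol is taken as a catalogue compound, and the ligand enantiomer in step 6 is taken to be the one that delivers the 3S enolate.

Step 1
Reactants: 1 4-methoxybenzene-1,3-diol
Product: 2 4-methoxy-6-nitrosobenzene-1,3-diol
Conditions: NaNO2, AcOH, H2O, 0 °C
Reagents that add atoms: sodium nitrite, [Na+].[O-]N=O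
Why: Electrophilic aromatic nitrosation of the electron-rich resorcinol should occur at C6, para to one hydroxyl and ortho to the other, which puts the future nitrogen next to the oxygen that becomes the oxazole oxygen.

Step 2
Reactants: 2 4-methoxy-6-nitrosobenzene-1,3-diol
Product: 4 5-methoxy-2-methyl-1,3-benzoxazol-6-ol, via aminoresorcinol 3 (not isolated)
Conditions: H2 (1 atm), Pd/C, EtOH, rt; then MeC(OEt)3, TsOH (cat.), 80 °C
Reagents that add atoms: triethyl orthoacetate, CC(OCC)(OCC)OCC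
Why: Hydrogenation of the nitroso group gives the ortho-aminophenol, which undergoes the standard orthoester cyclocondensation to the 2-methylbenzoxazole through the only hydroxyl ortho to nitrogen, leaving the hydroxyl next to the methoxy group free.

Step 3
Reactants: 4 5-methoxy-2-methyl-1,3-benzoxazol-6-ol
Product: 5 7-[(dimethylamino)methyl]-5-methoxy-2-methyl-1,3-benzoxazol-6-ol
Conditions: aq. CH2O, aq. Me2NH, EtOH, 50 °C
Reagents that add atoms: formaldehyde, C=O; dimethylamine, CNC
Why: Phenol Mannich reaction, in which the iminium ion attacks ortho to the free hydroxyl, and C7 is the only open ortho position.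

Step 4
Reactants: 5 7-[(dimethylamino)methyl]-5-methoxy-2-methyl-1,3-benzoxazol-6-ol
Product: 6 1-[5-methoxy-2-methyl-6-(triisopropylsilyloxy)-1,3-benzoxazol-7-yl]-N,N-dimethylmethanamine
Conditions: TIPSOTf, Et3N, CH2Cl2, 0 °C
Reagents that add atoms: triisopropylsilyl triflate, CC(C)[Si](OS(=O)(=O)C(F)(F)F)(C(C)C)C(C)C
Why: Standard phenol silylation gives a bulky silyl ether that should withstand the organometallic, enolate, dilute-acid and palladium steps and is removed by fluoride at the end.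

Step 5
Reactants: 6 1-[5-methoxy-2-methyl-6-(triisopropylsilyloxy)-1,3-benzoxazol-7-yl]-N,N-dimethylmethanamine
Product: 7 7-(chloromethyl)-5-methoxy-2-methyl-6-(triisopropylsilyloxy)-1,3-benzoxazole (ArCH2Cl)
Conditions: ClCO2Et, CH2Cl2, 0 °C to rt
Reagents that add atoms: ethyl chloroformate, CCOC(Cl)=O
Why: Chloroformate dealkylation of a benzylic tertiary amine (von Braun type), in which N-acylation gives an acylammonium ion from which chloride displaces the carbamate at the electron-rich benzylic carbon.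

Step 6
Reactants: 8 2-methylcyclohex-2-en-1-one
Product: 10 trimethyl{[(3S)-2,3-dimethylcyclohex-1-en-1-yl]oxy}silane, via aluminium enolate 9 (not isolated)
Conditions: Me3Al, CuTC (CuO2CC4H3S, 2 mol %), BINOL bis(1-phenylethyl)amine phosphoramidite ligand (4 mol %), Et2O, −30 °C; then TMSOTf, THF, −30 to 0 °C
Reagents that add atoms: trimethylaluminium, C[Al](C)C; trimethylsilyl triflate, C[Si](C)(C)OS(=O)(=O)C(F)(F)F
Why: Copper-catalysed asymmetric conjugate addition of Me3Al to the 2-substituted enone sets the C8 methyl stereocentre (3S) under control of the chiral phosphoramidite, and O-silylation of the aluminium enolate fixes the enolate regiochemistry.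

Step 7
Reactants: 10 trimethyl{[(3S)-2,3-dimethylcyclohex-1-en-1-yl]oxy}silane; 7 ArCH2Cl
Product: 12 (2R,3S)-2-(ArCH2)-2,3-dimethylcyclohexan-1-one, via lithium enolate 11 (not isolated)
Conditions: MeLi, THF, 0 °C; then 7, DMPU, Bu4NI (cat.), −78 to 0 °C
Reagents that add atoms: none
Why: Stork-type regiospecific release of the lithium enolate with MeLi and SN2 benzylation, in which the electrophile approaches C9 anti to the pseudoaxial C8 methyl group, so the quaternary C9 should form with ArCH2 trans to the C8 methyl (2R,3S).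

Step 8
Reactants: 12 (2R,3S)-2-(ArCH2)-2,3-dimethylcyclohexan-1-one
Product: 14 (2R,3S)-2-(ArCH2)-2,3,6-trimethylcyclohexan-1-one (C6 epimers), via lithium enolate 13 (not isolated)
Conditions: LiN(iPr)2, THF, −78 °C; MeI, −78 to −20 °C
Reagents that add atoms: iodomethane, CI
Why: Kinetic enolate methylation at C5, the only enolisable α-carbon because C9 is quaternary; the configuration of the new centre is irrelevant since C5 becomes sp2 in step 9.

Step 9
Reactants: 14 (2R,3S)-2-(ArCH2)-2,3,6-trimethylcyclohexan-1-one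
Product: 16 (5S,6R)-6-(ArCH2)-2,5,6-trimethylcyclohex-2-en-1-one, via silyl enol ether 15 (not isolated)
Conditions: TMSOTf, Et3N, CH2Cl2, 0 °C; then Pd(OAc)2 (1.1 equiv), MeCN, rt
Reagents that add atoms: none
Why: Saegusa–Ito oxidation, in which the only possible silyl enol ether (C10=C5) forms an oxa-π-allyl complex of divalent palladium that undergoes β-hydride elimination into the ring (C6–H) to give the 2-methyl enone.

Step 10
Reactants: 16 (5S,6R)-6-(ArCH2)-2,5,6-trimethylcyclohex-2-en-1-one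
Product: 18 (1R,5S,6R)-6-(ArCH2)-1-[2-(1,3-dioxolan-2-yl)ethyl]-2,5,6-trimethylcyclohex-2-en-1-yl methyl carbonate, via magnesium alkoxide 17 (not isolated)
Conditions: BrMgCH2CH2CH(OCH2CH2O), CeCl3, THF, −78 °C; then ClCO2Me, −78 °C to rt
Reagents that add atoms: 2-(1,3-dioxolan-2-yl)ethylmagnesium bromide, Br[Mg]CCC1OCCO1; methyl chloroformate, COC(Cl)=O
Why: Organocerium 1,2-addition to the hindered enone carbonyl (CeCl3 suppresses enolisation and conjugate addition) should occur from the α face, anti to the axial C9 methyl group, placing the C10 oxygen on the β face, and the alkoxide is acylated in the same flask.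

Step 11
Reactants: 18 (1R,5S,6R)-6-(ArCH2)-1-[2-(1,3-dioxolan-2-yl)ethyl]-2,5,6-trimethylcyclohex-2-en-1-yl methyl carbonate
Product: 19 2-{2-[(1R,5S,6R)-6-(ArCH2)-2,5,6-trimethylcyclohex-2-en-1-yl]ethyl}-1,3-dioxolane
Conditions: Pd(OAc)2 (5 mol %), n-Bu3P, HCO2NH4, 1,4-dioxane, 80 °C
Reagents that add atoms: none
Why: Tsuji hydrogenolysis of an allylic carbonate with formate, in which zerovalent palladium ionises the carbonate with inversion (Pd on the α face) and internal hydride delivery to the more substituted allyl terminus C10 should set C10–H α (side chain β) and leave the alkene at C5=C6.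

Step 12
Reactants: 19 2-{2-[(1R,5S,6R)-6-(ArCH2)-2,5,6-trimethylcyclohex-2-en-1-yl]ethyl}-1,3-dioxolane
Product: 20 3-[(1R,5S,6R)-6-(ArCH2)-2,5,6-trimethylcyclohex-2-en-1-yl]propanal
Conditions: 1 M HCl, THF, rt
Reagents that add atoms: water, O
Why: Acid-catalysed acetal hydrolysis under mild aqueous conditions that the aryl silyl ether, the benzoxazole and the trisubstituted alkene should tolerate.

Step 13
Reactants: 20 3-[(1R,5S,6R)-6-(ArCH2)-2,5,6-trimethylcyclohex-2-en-1-yl]propanal
Product: 21 (1R,5S,6R)-6-(ArCH2)-1-[(3Z)-4-iodopent-3-en-1-yl]-2,5,6-trimethylcyclohex-2-ene (ring locants as in 19)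
Conditions: [Ph3PCH2CH3]I, n-BuLi, THF, 0 °C; I2, −78 °C; NaN(SiMe3)2, −20 °C; then 20, −78 °C to rt
Reagents that add atoms: ethyltriphenylphosphonium iodide, CC[P+](c1ccccc1)(c1ccccc1)c1ccccc1.[I-]; iodine, II
Why: Stork–Zhao olefination, in which the α-iodo ylide reacts with the aldehyde under kinetic control to give the (Z)-2-iodoalk-2-ene with iodine cis to the chain.

Step 14
Reactants: 21 (1R,5S,6R)-6-(ArCH2)-1-[(3Z)-4-iodopent-3-en-1-yl]-2,5,6-trimethylcyclohex-2-ene
Product: 22 5-methoxy-2-methyl-7-{[(1R,2S,4aR,8aS)-1,2,4a,5-tetramethyl-1,2,4a,7,8,8a-hexahydronaphthalen-1-yl]methyl}-6-(triisopropylsilyloxy)-1,3-benzoxazole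
Conditions: Pd(OAc)2 (10 mol %), PPh3 (30 mol %), Ag2CO3, MeCN, 80 °C
Reagents that add atoms: none
Why: Intramolecular Heck reaction: zerovalent palladium inserts into the C4–I bond with retention of the Z geometry, the alkenylpalladium adds syn across C5=C6 (C4 to C5, Pd to C6) and syn β-hydride elimination towards C7 releases the diene and a palladium hydride that Ag2CO3 quenches. The closest known reaction type is the Heck cyclisation of alkenyl halides onto trisubstituted cycloalkenes that builds quaternary ring-fusion carbons. Ring A closes in the 6-exo-trig mode, and the Z geometry (iodine cis to C2) is what allows the C3=C4 double bond to end up inside the new ring. The new quaternary stereocentre C5 is controlled by C10: the three-carbon tether sits on the β face, so the alkenylpalladium can only reach the β face of C5, which should give the cis ring fusion with the C5 methyl α. The step needs 6-exo over 7-endo insertion and no migration of the new C6=C7 bond towards C8; the short tether secures the first, and the silver salt together with the absence of hydrogen on C5 secures the second.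

Step 15
Reactants: 22 the hexahydronaphthalene diene from step 14
Product: 23 5-methoxy-2-methyl-7-{[(1R,2S,4aR,8aS)-1,2,4a,5-tetramethyl-1,2,3,4,4a,7,8,8a-octahydronaphthalen-1-yl]methyl}-6-(triisopropylsilyloxy)-1,3-benzoxazole
Conditions: H2 (3 atm), RhCl(PPh3)3 (10 mol %), benzene/EtOH, rt
Reagents that add atoms: none
Why: Homogeneous hydrogenation with Wilkinson's catalyst distinguishes alkenes by substitution, so the cis-disubstituted C6=C7 bond should be saturated while the trisubstituted C3=C4 bond next to the quaternary C5 remains; no stereocentre is formed.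

Step 16
Reactants: 23 the silyl ether from step 15
Product: 24 5-methoxy-2-methyl-7-{[(1R,2S,4aR,8aS)-1,2,4a,5-tetramethyl-1,2,3,4,4a,7,8,8a-octahydronaphthalen-1-yl]methyl}-1,3-benzoxazol-6-ol (CNP0149771.1)
Conditions: Bu4NF, THF, 0 °C
Reagents that add atoms: none
Why: Fluoride cleavage of the aryl silyl ether under conditions that leave the benzoxazole and the alkene untouched should give the free phenol.

Compound list
1 | 4-methoxybenzene-1,3-diol | COc1ccc(O)cc1O | starting material
2 | 4-methoxy-6-nitrosobenzene-1,3-diol | COc1cc(N=O)c(O)cc1O | intermediate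
3 | 4-amino-6-methoxybenzene-1,3-diol | COc1cc(N)c(O)cc1O | intermediate
4 | 5-methoxy-2-methyl-1,3-benzoxazol-6-ol | COc1cc2nc(C)oc2cc1O | intermediate
5 | 7-[(dimethylamino)methyl]-5-methoxy-2-methyl-1,3-benzoxazol-6-ol | COc1cc2nc(C)oc2c(CN(C)C)c1O | intermediate
6 | 1-[5-methoxy-2-methyl-6-(triisopropylsilyloxy)-1,3-benzoxazol-7-yl]-N,N-dimethylmethanamine | COc1cc2nc(C)oc2c(CN(C)C)c1O[Si](C(C)C)(C(C)C)C(C)C | intermediate
7 | 7-(chloromethyl)-5-methoxy-2-methyl-6-(triisopropylsilyloxy)-1,3-benzoxazole (ArCH2Cl) | COc1cc2nc(C)oc2c(CCl)c1O[Si](C(C)C)(C(C)C)C(C)C | intermediate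
8 | 2-methylcyclohex-2-en-1-one | CC1=CCCCC1=O | starting material
9 | dimethylaluminium (3S)-2,3-dimethylcyclohex-1-en-1-olate | C[Al](C)OC1=C(C)[C@@H](C)CCC1 | intermediate
10 | trimethyl{[(3S)-2,3-dimethylcyclohex-1-en-1-yl]oxy}silane | C[Si](C)(C)OC1=C(C)[C@@H](C)CCC1 | intermediate
11 | lithium (3S)-2,3-dimethylcyclohex-1-en-1-olate | [Li]OC1=C(C)[C@@H](C)CCC1 | intermediate
12 | (2R,3S)-2-(ArCH2)-2,3-dimethylcyclohexan-1-one | COc1cc2nc(C)oc2c(C[C@]3(C)[C@@H](C)CCCC3=O)c1O[Si](C(C)C)(C(C)C)C(C)C | intermediate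
13 | lithium (5S,6R)-6-(ArCH2)-5,6-dimethylcyclohex-1-en-1-olate | COc1cc2nc(C)oc2c(C[C@]3(C)[C@@H](C)CCC=C3O[Li])c1O[Si](C(C)C)(C(C)C)C(C)C | intermediate
14 | (2R,3S)-2-(ArCH2)-2,3,6-trimethylcyclohexan-1-one, C6 epimers | COc1cc2nc(C)oc2c(C[C@]3(C)[C@@H](C)CCC(C)C3=O)c1O[Si](C(C)C)(C(C)C)C(C)C | intermediate
15 | trimethyl{[(5S,6R)-6-(ArCH2)-2,5,6-trimethylcyclohex-1-en-1-yl]oxy}silane | COc1cc2nc(C)oc2c(C[C@]3(C)[C@@H](C)CCC(C)=C3O[Si](C)(C)C)c1O[Si](C(C)C)(C(C)C)C(C)C | intermediate
16 | (5S,6R)-6-(ArCH2)-2,5,6-trimethylcyclohex-2-en-1-one | COc1cc2nc(C)oc2c(C[C@]3(C)[C@@H](C)CC=C(C)C3=O)c1O[Si](C(C)C)(C(C)C)C(C)C | intermediate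
17 | bromomagnesium (1R,5S,6R)-6-(ArCH2)-1-[2-(1,3-dioxolan-2-yl)ethyl]-2,5,6-trimethylcyclohex-2-en-1-olate | COc1cc2nc(C)oc2c(C[C@]3(C)[C@@H](C)CC=C(C)[C@]3(O[Mg]Br)CCC4OCCO4)c1O[Si](C(C)C)(C(C)C)C(C)C | intermediate
18 | (1R,5S,6R)-6-(ArCH2)-1-[2-(1,3-dioxolan-2-yl)ethyl]-2,5,6-trimethylcyclohex-2-en-1-yl methyl carbonate | COc1cc2nc(C)oc2c(C[C@]3(C)[C@@H](C)CC=C(C)[C@]3(OC(=O)OC)CCC4OCCO4)c1O[Si](C(C)C)(C(C)C)C(C)C | intermediate
19 | 2-{2-[(1R,5S,6R)-6-(ArCH2)-2,5,6-trimethylcyclohex-2-en-1-yl]ethyl}-1,3-dioxolane | COc1cc2nc(C)oc2c(C[C@]3(C)[C@@H](C)CC=C(C)[C@H]3CCC4OCCO4)c1O[Si](C(C)C)(C(C)C)C(C)C | intermediate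
20 | 3-[(1R,5S,6R)-6-(ArCH2)-2,5,6-trimethylcyclohex-2-en-1-yl]propanal | COc1cc2nc(C)oc2c(C[C@]3(C)[C@@H](C)CC=C(C)[C@H]3CCC=O)c1O[Si](C(C)C)(C(C)C)C(C)C | intermediate
21 | (1R,5S,6R)-6-(ArCH2)-1-[(3Z)-4-iodopent-3-en-1-yl]-2,5,6-trimethylcyclohex-2-ene (ring locants as in 19) | COc1cc2nc(C)oc2c(C[C@]3(C)[C@@H](C)CC=C(C)[C@H]3CC/C=C(/C)I)c1O[Si](C(C)C)(C(C)C)C(C)C | intermediate
22 | 5-methoxy-2-methyl-7-{[(1R,2S,4aR,8aS)-1,2,4a,5-tetramethyl-1,2,4a,7,8,8a-hexahydronaphthalen-1-yl]methyl}-6-(triisopropylsilyloxy)-1,3-benzoxazole | COc1cc2nc(C)oc2c(C[C@]3(C)[C@@H](C)C=C[C@@]4(C)C(C)=CCC[C@@H]34)c1O[Si](C(C)C)(C(C)C)C(C)C | intermediate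
23 | 5-methoxy-2-methyl-7-{[(1R,2S,4aR,8aS)-1,2,4a,5-tetramethyl-1,2,3,4,4a,7,8,8a-octahydronaphthalen-1-yl]methyl}-6-(triisopropylsilyloxy)-1,3-benzoxazole | COc1cc2nc(C)oc2c(C[C@]3(C)[C@@H](C)CC[C@@]4(C)C(C)=CCC[C@@H]34)c1O[Si](C(C)C)(C(C)C)C(C)C | intermediate
24 | 5-methoxy-2-methyl-7-{[(1R,2S,4aR,8aS)-1,2,4a,5-tetramethyl-1,2,3,4,4a,7,8,8a-octahydronaphthalen-1-yl]methyl}-1,3-benzoxazol-6-ol | COc1cc2nc(C)oc2c(C[C@]2(C)[C@@H](C)CC[C@@]3(C)C(C)=CCC[C@@H]23)c1O | target

Total step count: 16. Longest linear sequence: 15 steps (steps 1–5, then 7–16).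

Steps most likely to fail

Step 14. Carbopalladation of the hindered trisubstituted C5=C6 bond may be slow, so that protodeiodination or palladium hydride-mediated double-bond migration outruns ring closure. The fallback makes C5 a nucleophile instead and sets out from 19. Hydroboration–oxidation of the C5=C6 bond (BH3·THF; NaOH, H2O2) would give the C6 alcohol 2-{2-[6-(ArCH2)-3-hydroxy-2,5,6-trimethylcyclohexyl]ethyl}-1,3-dioxolane F1. Dess–Martin oxidation would give the C6 ketone F2, and acetal hydrolysis (1 M HCl, THF) the keto aldehyde F3. Stork–Zhao olefination of the aldehyde would give the (Z)-alkenyl iodide ketone F4. Palladium-catalysed intramolecular α-alkenylation of the ketone enolate (Pd2(dba)3, a bulky phosphine, KOt-Bu, THF) would then close ring A through the C5 enolate carbon to the cis-fused C6 ketone F5. Its enol triflate F6 (KN(SiMe3)2, PhNTf2) would be reduced with Pd(OAc)2, PPh3, HCO2H and Bu3N, and the route is rejoined at 22.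

Step 11. Hydride may be delivered to the less hindered allyl terminus C6, or the allylpalladium intermediate may lose a β-hydrogen to give a diene, because C10 lies next to the quaternary C9. The fallback sets out from 16 and moves the controlling stereocentre to C6. The same organocerium addition with aqueous work-up would give the tertiary allylic alcohol F7; either C10 epimer serves, so the facial course of the addition no longer matters. Pyridinium chlorochromate ([C5H5NH][CrO3Cl]) would effect the oxidative 1,3-transposition to the enone F8. Reagent-controlled reduction ((S)-2-methyl-CBS-oxazaborolidine, BH3·SMe2) would give the C6 β-alcohol F9. Myers reductive transposition (2-nitrobenzenesulfonylhydrazide, PPh3, DEAD) would proceed by Mitsunobu inversion at C6 and sigmatropic loss of N2 from the allylic diazene, delivering hydrogen to the α face of C10, and the route is rejoined at 19.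

Step 7. C-alkylation of the tetrasubstituted enolate by the doubly ortho-substituted benzylic chloride may be slow, allowing O-alkylation, proton transfer or low facial selectivity. The fallback replaces the SN2 step by conjugate addition to an ortho-quinone methide and sets out from 5 (with 10). Methylation of the amine with MeI would give the ammonium iodide F10. Two equivalents of lithium enolate 11 would then unmask the quinone methide from it by deprotonation and loss of trimethylamine and add to its methylene carbon, giving the phenol ketone F11. Silylation (TIPSOTf, Et3N) rejoins the route at 12.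

Further compounds
F1 | step 14 | 2-{2-[6-(ArCH2)-3-hydroxy-2,5,6-trimethylcyclohexyl]ethyl}-1,3-dioxolane, C1, C5, C6 as in 19, C2/C3 epimers | COc1cc2nc(C)oc2c(C[C@]3(C)[C@@H](C)CC(O)C(C)[C@H]3CCC4OCCO4)c1O[Si](C(C)C)(C(C)C)C(C)C
F2 | step 14 | 4-(ArCH2)-3-[2-(1,3-dioxolan-2-yl)ethyl]-2,4,5-trimethylcyclohexan-1-one, C2 epimers | COc1cc2nc(C)oc2c(C[C@]3(C)[C@@H](C)CC(=O)C(C)[C@H]3CCC4OCCO4)c1O[Si](C(C)C)(C(C)C)C(C)C
F3 | step 14 | 3-[6-(ArCH2)-2,5,6-trimethyl-3-oxocyclohexyl]propanal | COc1cc2nc(C)oc2c(C[C@]3(C)[C@@H](C)CC(=O)C(C)[C@H]3CCC=O)c1O[Si](C(C)C)(C(C)C)C(C)C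
F4 | step 14 | 4-(ArCH2)-3-[(3Z)-4-iodopent-3-en-1-yl]-2,4,5-trimethylcyclohexan-1-one | COc1cc2nc(C)oc2c(C[C@]3(C)[C@@H](C)CC(=O)C(C)[C@H]3CC/C=C(/C)I)c1O[Si](C(C)C)(C(C)C)C(C)C
F5 | step 14 | 1-(ArCH2)-1,2,4a,5-tetramethyl-2,3,4a,7,8,8a-hexahydronaphthalen-4(1H)-one, cis-fused, configured as 23 | COc1cc2nc(C)oc2c(C[C@]3(C)[C@@H](C)CC(=O)[C@@]4(C)C(C)=CCC[C@@H]34)c1O[Si](C(C)C)(C(C)C)C(C)C
F6 | step 14 | 1-(ArCH2)-1,2,4a,5-tetramethyl-1,2,4a,7,8,8a-hexahydronaphthalen-4-yl trifluoromethanesulfonate | COc1cc2nc(C)oc2c(C[C@]3(C)[C@@H](C)C=C(OS(=O)(=O)C(F)(F)F)[C@@]4(C)C(C)=CCC[C@@H]34)c1O[Si](C(C)C)(C(C)C)C(C)C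
F7 | step 11 | (5S,6R)-6-(ArCH2)-1-[2-(1,3-dioxolan-2-yl)ethyl]-2,5,6-trimethylcyclohex-2-en-1-ol, C1 epimers | COc1cc2nc(C)oc2c(C[C@]3(C)[C@@H](C)CC=C(C)C3(O)CCC4OCCO4)c1O[Si](C(C)C)(C(C)C)C(C)C
F8 | step 11 | (4R,5S)-4-(ArCH2)-3-[2-(1,3-dioxolan-2-yl)ethyl]-2,4,5-trimethylcyclohex-2-en-1-one | COc1cc2nc(C)oc2c(C[C@]3(C)[C@@H](C)CC(=O)C(C)=C3CCC4OCCO4)c1O[Si](C(C)C)(C(C)C)C(C)C
F9 | step 11 | (1R,4R,5S)-4-(ArCH2)-3-[2-(1,3-dioxolan-2-yl)ethyl]-2,4,5-trimethylcyclohex-2-en-1-ol | COc1cc2nc(C)oc2c(C[C@]3(C)[C@@H](C)C[C@@H](O)C(C)=C3CCC4OCCO4)c1O[Si](C(C)C)(C(C)C)C(C)C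
F10 | step 7 | [(6-hydroxy-5-methoxy-2-methyl-1,3-benzoxazol-7-yl)methyl]trimethylammonium iodide | COc1cc2nc(C)oc2c(C[N+](C)(C)C)c1O.[I-]
F11 | step 7 | (2R,3S)-2-[(6-hydroxy-5-methoxy-2-methyl-1,3-benzoxazol-7-yl)methyl]-2,3-dimethylcyclohexan-1-one | COc1cc2nc(C)oc2c(C[C@]3(C)[C@@H](C)CCCC3=O)c1O
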